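**Plan**

- Ring A is numbered C1 (OMe), C2 (H), C3 (OH), C4 (carrying the C7 methylene to ring C), C5 (carrying the Ca–Cb bridge to ring B), C6 (H). The target has no stereocentre, so no stereocontrol is needed.
- Retrosynthesis first removes three benzyl ethers, then returns the C7 methylene to a diaryl ketone and cuts C7–ring C, giving a ring A methyl benzoate and 4-(benzyloxy)phenyllithium.
- Ring A is then cut at C5–C6 and C1–C2. The run C2–C3(O)–C4(C7)–C5(chain) is the diene C3–C6 of a 4-benzyloxy-6-alkyl-2-pyrone-5-carboxylate whose ester carbon is C7, and C6–C1(OMe) is 1,1-dimethoxyethene. CO2 and methanol are the leaving pieces.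
- The pyrone is cut to malonyl dichloride and a β-keto ester, and the latter at Ca–Cb to the methyl acetoacetate dianion and the ring B benzyl bromide.
- Forward order: Ca–Cb joined, pyrone ring closed, O-4 benzylated, ring A formed from the pyrone, ring C attached at C7, C7 deoxygenated, benzyl groups removed.

Key step: step 4

Remark: the target has no stereocentre, and 2-(benzyloxy)benzyl bromide is taken as a catalogue compound.

**Route**

Step 1
Reactants: 1 methyl acetoacetate; 2 2-(benzyloxy)benzyl bromide
Product: 4 methyl 5-[2-(benzyloxy)phenyl]-3-oxopentanoate, via acetoacetate dianion 3 (not isolated)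
Conditions: NaH, THF, 0 °C; n-BuLi, 0 °C; then 2, 0 °C → rt; aq. HCl
Reagents that add atoms: none
Why: Dianion γ-alkylation of a β-keto ester: the terminal carbanion of 3 is the more basic and more nucleophilic site and should be benzylated cleanly by the primary benzylic bromide in an SN2 reaction, with no stereocentre formed.

Step 2
Reactants: 4 methyl 5-[2-(benzyloxy)phenyl]-3-oxopentanoate; 5 malonyl dichloride
Product: 7 methyl 6-{2-[2-(benzyloxy)phenyl]ethyl}-4-hydroxy-2-oxo-2H-pyran-5-carboxylate, via acylated keto ester 6 (not isolated)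
Conditions: ClCH2CH2Cl, 25 → 60 °C, N2 sweep
Reagents that add atoms: none
Why: Cyclocondensation of malonyl dichloride with a β-keto ester is the classical entry to 5-alkoxycarbonyl-6-alkyl-4-hydroxy-2-pyrones: C-acylation at the doubly activated carbon gives 6, whose ketone enol oxygen closes the lactone on the second acid chloride, and the aryl benzyl ether should tolerate the HCl that is swept out.

Step 3
Reactants: 7 methyl 6-{2-[2-(benzyloxy)phenyl]ethyl}-4-hydroxy-2-oxo-2H-pyran-5-carboxylate
Product: 8 methyl 4-(benzyloxy)-6-{2-[2-(benzyloxy)phenyl]ethyl}-2-oxo-2H-pyran-5-carboxylate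
Conditions: BnOH, PPh3, DIAD, THF, 0 °C → rt
Reagents that add atoms: benzyl alcohol, OCc1ccccc1
Why: Mitsunobu etherification of the acidic 4-hydroxy-2-pyrone (a vinylogous carboxylic acid) with a primary alcohol is known to alkylate O-4 in preference to the lactone oxygen or C-3, and the neutral conditions leave lactone and ester untouched.

Step 4
Reactants: 8 methyl 4-(benzyloxy)-6-{2-[2-(benzyloxy)phenyl]ethyl}-2-oxo-2H-pyran-5-carboxylate; 9 1,1-dimethoxyethene
Product: 12 methyl 2-(benzyloxy)-6-{2-[2-(benzyloxy)phenyl]ethyl}-4-methoxybenzoate, via bicyclic lactone 10 (not isolated), via cyclohexadiene ketal 11 (not isolated)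
Conditions: 9 (5 equiv), toluene, sealed tube, 140 °C
Reagents that add atoms: none
Why: The nucleophilic CH2 of ketene acetal 9 should bond to pyrone C-6 (the chain-bearing carbon, β to the 5-ester and δ to the lactone carbonyl) and the acetal carbon to the alkoxy-activated C-3, a polar, asynchronous inverse-electron-demand [4+2] cycloaddition that gives bridged lactone 10. Retro-[4+2] extrusion of CO2 from 10 gives cyclohexadiene ketal 11, which aromatises by 1,2-elimination of methanol, so ring A is closed as a six-membered carbocycle by [4+2] cycloaddition with two new C–C bonds (C5–C6 and C1–C2 of ring A). The closest known reaction type is the Diels–Alder/decarboxylation/alcohol-elimination sequence of 2-pyrone-5-carboxylates such as methyl coumalate with ketene acetals, which gives 4-alkoxybenzoates with the same orientation. No stereocentre remains, since the two bridgehead centres of racemic 10 are erased on aromatisation. The selectivity required is regiochemical (OMe para to the ester and meta to the chain) and is secured by the push–pull polarisation of the diene (electrophilic C-6, nucleophilic C-3) matched with the polarised ketene acetal; the lower electron demand of the 4-benzyloxy pyrone is offset by excess 9, high concentration and sealed-tube heating.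

Step 5
Reactants: 12 methyl 2-(benzyloxy)-6-{2-[2-(benzyloxy)phenyl]ethyl}-4-methoxybenzoate; 13 1-(benzyloxy)-4-bromobenzene
Product: 16 [2-(benzyloxy)-6-{2-[2-(benzyloxy)phenyl]ethyl}-4-methoxyphenyl][4-(benzyloxy)phenyl]methanone, via aryllithium 14 (not isolated), via lithium hemiketal 15 (not isolated)
Conditions: 13, n-BuLi, THF, −78 °C; then 12, −78 → −40 °C; aq. HCl
Reagents that add atoms: none
Why: Bromine–lithium exchange followed by nucleophilic acyl substitution: the di-ortho-substituted adduct 15 should persist at low temperature and the twisted, shielded diaryl ketone released on quench is a poor electrophile, so a single aryl group is expected to add.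

Step 6
Reactants: 16 [2-(benzyloxy)-6-{2-[2-(benzyloxy)phenyl]ethyl}-4-methoxyphenyl][4-(benzyloxy)phenyl]methanone
Product: 18 1-(benzyloxy)-2-{[4-(benzyloxy)phenyl]methyl}-3-{2-[2-(benzyloxy)phenyl]ethyl}-5-methoxybenzene, via diarylcarbinol 17 (not isolated)
Conditions: Et3SiH (3 equiv), CF3CO2H, CH2Cl2, 0 °C → rt
Reagents that add atoms: none
Why: Ionic hydrogenation: protonation of the electron-rich diaryl ketone, hydride transfer from Et3SiH to give 17, ionisation to the doubly benzylic, alkoxy-stabilised cation and a second hydride transfer should deliver the methylene, while aryl benzyl ethers are expected to survive CF3CO2H in CH2Cl2 at this temperature.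

Step 7
Reactants: 18 1-(benzyloxy)-2-{[4-(benzyloxy)phenyl]methyl}-3-{2-[2-(benzyloxy)phenyl]ethyl}-5-methoxybenzene
Product: 19 2-[(4-hydroxyphenyl)methyl]-3-[2-(2-hydroxyphenyl)ethyl]-5-methoxyphenol (target)
Conditions: H2 (1 atm), Pd/C, EtOAc–MeOH, rt
Reagents that add atoms: none
Why: Catalytic hydrogenolysis of the three aryl benzyl ethers over Pd/C is standard, and the methyl ether, the diarylmethane and the bibenzyl C–C bonds are inert under these conditions.

**Compound list**

1 | methyl acetoacetate (methyl 3-oxobutanoate) | COC(=O)CC(C)=O | starting material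
2 | 2-(benzyloxy)benzyl bromide [1-(benzyloxy)-2-(bromomethyl)benzene] | BrCc1ccccc1OCc1ccccc1 | starting material
3 | sodium lithium dienolate (dianion) of methyl acetoacetate | C=C([O-])C=C([O-])OC.[Na+].[Li+] | intermediate (not isolated)
4 | methyl 5-[2-(benzyloxy)phenyl]-3-oxopentanoate | COC(=O)CC(=O)CCc1ccccc1OCc1ccccc1 | intermediate
5 | malonyl dichloride (propanedioyl dichloride) | O=C(Cl)CC(Cl)=O | starting material
6 | methyl 5-[2-(benzyloxy)phenyl]-2-(3-chloro-3-oxopropanoyl)-3-oxopentanoate | COC(=O)C(C(=O)CC(Cl)=O)C(=O)CCc1ccccc1OCc1ccccc1 | intermediate (not isolated)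
7 | methyl 6-{2-[2-(benzyloxy)phenyl]ethyl}-4-hydroxy-2-oxo-2H-pyran-5-carboxylate | COC(=O)c1c(O)cc(=O)oc1CCc1ccccc1OCc1ccccc1 | intermediate
8 | methyl 4-(benzyloxy)-6-{2-[2-(benzyloxy)phenyl]ethyl}-2-oxo-2H-pyran-5-carboxylate | COC(=O)c1c(OCc2ccccc2)cc(=O)oc1CCc1ccccc1OCc1ccccc1 | intermediate (key-step precursor)
9 | 1,1-dimethoxyethene (ketene dimethyl acetal) | C=C(OC)OC | starting material
10 | methyl 5-(benzyloxy)-1-{2-[2-(benzyloxy)phenyl]ethyl}-8,8-dimethoxy-3-oxo-2-oxabicyclo[2.2.2]oct-5-ene-6-carboxylate (racemic) | COC(=O)C1=C(OCc2ccccc2)C2C(=O)OC1(CCc1ccccc1OCc1ccccc1)CC2(OC)OC | intermediate (not isolated)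
11 | methyl 6-(benzyloxy)-2-{2-[2-(benzyloxy)phenyl]ethyl}-4,4-dimethoxycyclohexa-1,5-diene-1-carboxylate | COC(=O)C1=C(CCc2ccccc2OCc2ccccc2)CC(OC)(OC)C=C1OCc1ccccc1 | intermediate (not isolated)
12 | methyl 2-(benzyloxy)-6-{2-[2-(benzyloxy)phenyl]ethyl}-4-methoxybenzoate | COC(=O)c1c(OCc2ccccc2)cc(OC)cc1CCc1ccccc1OCc1ccccc1 | intermediate (key-step product)
13 | 1-(benzyloxy)-4-bromobenzene | Brc1ccc(OCc2ccccc2)cc1 | starting material
14 | [4-(benzyloxy)phenyl]lithium | [Li]c1ccc(OCc2ccccc2)cc1 | intermediate (not isolated)
15 | lithium [2-(benzyloxy)-6-{2-[2-(benzyloxy)phenyl]ethyl}-4-methoxyphenyl][4-(benzyloxy)phenyl]methoxymethanolate (racemic) | [Li+].COc1cc(OCc2ccccc2)c(C([O-])(OC)c2ccc(OCc3ccccc3)cc2)c(CCc2ccccc2OCc2ccccc2)c1 | intermediate (not isolated)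
16 | [2-(benzyloxy)-6-{2-[2-(benzyloxy)phenyl]ethyl}-4-methoxyphenyl][4-(benzyloxy)phenyl]methanone | COc1cc(OCc2ccccc2)c(C(=O)c2ccc(OCc3ccccc3)cc2)c(CCc2ccccc2OCc2ccccc2)c1 | intermediate
17 | [2-(benzyloxy)-6-{2-[2-(benzyloxy)phenyl]ethyl}-4-methoxyphenyl][4-(benzyloxy)phenyl]methanol (racemic) | COc1cc(OCc2ccccc2)c(C(O)c2ccc(OCc3ccccc3)cc2)c(CCc2ccccc2OCc2ccccc2)c1 | intermediate (not isolated)
18 | 1-(benzyloxy)-2-{[4-(benzyloxy)phenyl]methyl}-3-{2-[2-(benzyloxy)phenyl]ethyl}-5-methoxybenzene | COc1cc(OCc2ccccc2)c(Cc2ccc(OCc3ccccc3)cc2)c(CCc2ccccc2OCc2ccccc2)c1 | intermediate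
19 | 2-[(4-hydroxyphenyl)methyl]-3-[2-(2-hydroxyphenyl)ethyl]-5-methoxyphenol | COc1cc(O)c(Cc2ccc(O)cc2)c(CCc2ccccc2O)c1 | target

**Summary**

Total step count: 7. Longest linear sequence: 7 steps (1 to 19); the aryllithium is made in the flask in step 5, so there is no separate branch.

**Steps most likely to fail**

Step 4. The cycloaddition may be too slow at a tetrasubstituted, alkoxy-deactivated diene terminus. Thermal oligomerisation of the ketene acetal, or conjugate addition with opening of the pyrone and no ring closure, could then take over. The fallback sets out from bromide 2 and comes back at 12, and takes ring A from a purchased arene instead of building it. Methyl orsellinate F1 (methyl 2,4-dihydroxy-6-methylbenzoate) would be methylated at the non-chelated 4-hydroxyl (MeI, K2CO3, acetone) to methyl 2-hydroxy-4-methoxy-6-methylbenzoate F2. Benzylation (BnBr, K2CO3, DMF, 60 °C) would give methyl 2-(benzyloxy)-4-methoxy-6-methylbenzoate F3. Lateral deprotonation of the ortho-methyl group with LiN(iPr)2 in THF at −78 °C would give the benzylic lithio species F4, whose alkylation with 2 should give 12.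

Step 5. The aryllithium may deprotonate the benzylic CH2 ortho to the ester instead of adding. Addition may also stall at the di-ortho-substituted carbonyl, or a second aryl group may add after early collapse of the hemiketal. The fallback sets out from 12 and comes back at carbinol 17, using an aldehyde as the electrophile. LiAlH4 in THF at 0 °C would reduce the ester to [2-(benzyloxy)-6-{2-[2-(benzyloxy)phenyl]ethyl}-4-methoxyphenyl]methanol F5. MnO2 in CH2Cl2 would oxidise this to 2-(benzyloxy)-6-{2-[2-(benzyloxy)phenyl]ethyl}-4-methoxybenzaldehyde F6. Addition of aryllithium 14 at −78 °C should then give 17 in isolated form, which is carried to 18 under the conditions of step 6.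

Step 2. A second molecule of malonyl dichloride may acylate C-3 of the newly formed hydroxypyrone, O-acylation may compete with C-acylation, and the HCl released may cleave the aryl benzyl ether. The fallback sets out from 4 and comes back at 7, forming the two bonds one at a time without HCl. C-Acylation of 4 with methyl 3-chloro-3-oxopropanoate under soft enolisation (MgCl2, pyridine, CH2Cl2, 0 °C) would give dimethyl 2-{3-[2-(benzyloxy)phenyl]propanoyl}-3-oxopentanedioate F7. Heating F7 in toluene with catalytic TsOH while methanol distils should close the lactone through the ketone enol oxygen to give 7.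

**Further compounds**

F1 | step 4 | methyl 2,4-dihydroxy-6-methylbenzoate (methyl orsellinate) | COC(=O)c1c(C)cc(O)cc1O
F2 | step 4 | methyl 2-hydroxy-4-methoxy-6-methylbenzoate | COC(=O)c1c(C)cc(OC)cc1O
F3 | step 4 | methyl 2-(benzyloxy)-4-methoxy-6-methylbenzoate | COC(=O)c1c(C)cc(OC)cc1OCc1ccccc1
F4 | step 4 | methyl 2-(benzyloxy)-6-(lithiomethyl)-4-methoxybenzoate | [Li]Cc1cc(OC)cc(OCc2ccccc2)c1C(=O)OC
F5 | step 5 | [2-(benzyloxy)-6-{2-[2-(benzyloxy)phenyl]ethyl}-4-methoxyphenyl]methanol | COc1cc(OCc2ccccc2)c(CO)c(CCc2ccccc2OCc2ccccc2)c1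
F6 | step 5 | 2-(benzyloxy)-6-{2-[2-(benzyloxy)phenyl]ethyl}-4-methoxybenzaldehyde | COc1cc(OCc2ccccc2)c(C=O)c(CCc2ccccc2OCc2ccccc2)c1
F7 | step 2 | dimethyl 2-{3-[2-(benzyloxy)phenyl]propanoyl}-3-oxopentanedioate | COC(=O)CC(=O)C(C(=O)OC)C(=O)CCc1ccccc1OCc1ccccc1
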